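(Its constants were chosen freely.)

Every exchange, first, second or third, takes one incoming ligand and gives one leaving ligand, so the ligand used counts the exchanges made, whatever the clock says.

starting complex 0.54 M; incoming ligand 0.500 equiv; capture agent 0.540 M; time 8.0 d

    complex with two exchanged + capture agent → trapped intermediate (k1 = 1.8 L mol⁻¹ h⁻¹)
    complex with one exchanged + incoming ligand → leaving ligand + complex with two exchanged (k2 = 0.66 L mol⁻¹ h⁻¹)
    complex with two exchanged + incoming ligand → leaving ligand + complex with three exchanged (k3 = 0.56 L mol⁻¹ h⁻¹)
    starting complex + incoming ligand → leaving ligand + complex with one exchanged (k4 = 0.76 L mol⁻¹ h⁻¹)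
    leaving ligand + incoming ligand ⇌ idle adduct, settled at all times (K5 = 5.9 L mol⁻¹)

- what is said of leaving ligand includes idle adduct
- run time (flask): 8.0 d

- part of the starting complex that has reacted at 8.0 d
- share of the unused incoming ligand that is free and not bound as idle adduct, at 8.0 d

In this flask the incoming ligand is the limiting reagent, 0.270 M against 0.54 M of starting complex, and my first estimate gives each ligand to a fresh complex, which has 50.0% reacted. But the second exchange runs at 0.66 L mol⁻¹ h⁻¹ against 0.76 L mol⁻¹ h⁻¹ for the first, so I also try the opposite end, where each complex takes two ligands, and that gives 25.0%. To join the ends I take the constant of the second exchange over that of the first, the selectivity factor s = 0.868. Dividing the two rates removes free ligand, time and idle adduct, so with m the part of starting complex left and c the part reacted, the part standing as complex with one exchanged is a = (m^s − m)/(1 − s), and ligand used per complex charged, the third exchange apart, is 2c − a.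

Expanded for small conversion, this budget gives 42.2%. A truncated series is suspect, though, and the full rule there has a = 32.9% and uses 0.516 against a charge of 0.500 equiv. One more reacted complex costs 1.49 ligands at that point, so I step back to 41.2%.

The third exchange I leave out, because at the start capture runs at 0.972 h⁻¹ against 0.151 h⁻¹ for it. My next doubt is the clock: idle adduct slows the last ligand to a lifetime near 7.32 h, yet 8.0 d is far longer, so I set the exchanges equal to the charge. Leaving ligand then stands near 0.270 M, and the free share is 38.6%.

The forecast gives 41% and 38.6%, starting from this: “The incoming ligand is limiting and is used up within a few tens of hours”.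

The flask gives 41.0% and 38.6%. Left ten times as long, this flask still shows 41.0%. The neighbour charged with 1.20 equiv of incoming ligand keeps 22.6% of its starting complex, and the selectivity factor of 0.868 turns that into a = 37.1%. With its 2.22% of complex with three exchanged counted, that neighbour's exchanges come to 1.20 per starting complex charged.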